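At early times the fraction of substrate lost does not follow its charge: after 6.00 min the east run holds 83% of 2.1 mM, and the south run 86% of 71 mM. This reads as a step that goes with [substrate][partner B], each turn taking one partner B.

| flask | substrate | partner A | partner B | remark | time |
|---|---|---|---|---|---|
| east | 2.1 mM | 24 mM | 20 mM | run made earlier |  |
| south-west | 10 mM | 24 mM | 20 mM | run made earlier |  |
| south | 71 mM | 24 mM | 20 mM | run made earlier |  |
| autumn | 2.0 mM | 24.0 mM | 20.0 mM |  | 1.0 h |
| dawn | 6.0 mM | 24.0 mM | 20.0 mM |  | 1.0 h |
| summer | 20 mM | 24.0 mM | 20.0 mM |  | 1.0 h |
| dusk | 60 mM | 24.0 mM | 20.0 mM |  | 1.0 h |

| run | time / min | target / % | substrate / % |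
|---|---|---|---|
| east | 2.50 | 0 | 93 |
| east | 6.00 | 1 | 83 |
| east | 12.0 | 0 | 74 |
| east | 30.0 | 19 | 50 |
| south-west | 4.00 | 2 | 92 |
| south-west | 10.0 | 2 | 76 |
| south-west | 20.0 | 5 | 62 |
| south-west | 30.0 | 13 | 50 |
| south | 2.50 | 1 | 93 |
| south | 6.00 | 0 | 86 |
| south | 12.0 | 0 | 70 |
| south | 30.0 | 1 | 61 |

(each reading ± 1.5 percentage points)

- [target] at the end for autumn, dawn, summer, dusk, in this order
- the course of these numbers from the first flask to the last (falls, then rises / falls all the way / rises, then falls / rises all the way / hardly changes)

- in percentages every species weighs as the substrate in it: one side product counts as two
- reactions considered so far: substrate + partner B -> open intermediate; partner B + partner A -> second intermediate; open intermediate + second intermediate -> target; 2 second intermediate -> homo product; substrate + open intermediate -> side product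
- "hardly changes" means that all values lie within two and a half points (for a concentration: within two and a half percent of the largest)

East gives a fractional fall of 0.0311 /min with [partner B] at its charge of 20 mM. Turned round, this gives the pseudo-first-order life of partner B against substrate: the charge of partner B over that rate and over the charge of substrate. At the upper end, dusk, this life is 10.7 min, shorter than the hour. At the lower end, autumn, it is 5.37 h, longer than the hour. Low charges should therefore gain target with substrate, while high charges should lose the partner B that second intermediate also needs. The ends join where life equals hour, at 10.7 mM of substrate, so this reckoning commits to a course that rises, then falls; it gives no row.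

The weak link is one reading, a fall of 17 percentage points against a scatter of 1.5 points. South-west has fallen 24 points after 10.0 min, which gives the capture rate, the fractional fall of substrate with partner B at its charge, as 0.0274 /min. The join moves to 12.1 mM.

The forecast gives 1 mM, 2.6 mM, 4 mM and 2 mM, course rises, then falls, holding for dusk that “the substrate grabs B quickly, starving the second intermediate”.

The flask gives 0.768 mM, 1.87 mM, 3.12 mM and 2.02 mM, course rises, then falls.

    substrate + partner B → open intermediate (k = 1.40 /M/min)
    partner B + partner A → second intermediate (k = 0.680 /M/min)
    open intermediate + second intermediate → target (k = 9.80 /M/min)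
    2 second intermediate → homo product (k = 8.60 /M/min)
    substrate + open intermediate → side product (k = 1.70 /M/min)

With the capture rate, the life of partner B in dusk is 12.1 min, shorter than the hour. Partner B, the limiting reagent there, stands at 10.1% of its charge after 0.500 h and 1.68% after 1.00 h. Part of the low target in dusk is this wearing away of partner B: with it held off, target reaches 9.22 mM against 2.02 mM. In autumn the life is 6.07 h, longer than the 1.0 h of reaction, and the wearing away of partner B is a smaller part of the low target, a factor of 1.32 against 4.57 in dusk. Autumn's target is held down as well by the hour of the reading together with the step to homo product: after 10.0 h it stands at 1.68 mM.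

All runs are simulated for an exercise; the scatter is artificial.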